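**Plan**

1. The last disconnection cuts C2–C1 and O–C10. This opens the 3(2H)-furanone and the ten-membered carbocycle together and leads to the open-chain lactone 28. The enabling feature is that the furanone oxygen on quaternary C10 and the free hydroxyl on C9 are vicinal and anti, and C10 is α to the C1 ketone. C1–C10–C9 is therefore a ring-opened (E)-2-methyl-2,3-epoxy acyl group, and O–C3=C2 is the enolate of a methyl ketone.
2. Earlier cuts: C1 acid ← C1 alcohol ← Sharpless epoxide ← allylic oxidation of an isobutenyl group; C3 ketone ← Wacker oxidation of a vinyl group; C11 chlorohydrin ← spiro-epoxide ← α-methylene lactone; C8–C9 by thioester/alkenylboronic acid coupling; C4–C5 by crotylboration; C6–C7 by an Evans aldol of a succinate imide with acrolein.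
3. Forward order: the butanolide ring is made first (step 2), the chain is grown at C5 and then at C8, and the carbocycle and the furanone ring close together in step 20. One deprotection ends the route.
4. Stereochemistry: C6 and C7 come from the oxazolidinone auxiliary; C4 and C5 from the isopinocampheyl crotylborane; C8 from CBS reduction; C11 from attack anti to the C7 substituent; C9 and C10 from Sharpless epoxidation, with C10 inverted in the key step.

Key step: step 20

Remark: atoms are numbered as in germacranolides: C1 furanone C=O, C2=C3 enol ether, C4 (CH3), C5 (OH), C6 (lactone O), C7, C8 (tiglate), C9 (OH), C10 (CH3, furanone O), C11 (OH, CH2Cl), C12 lactone C=O, C13 CH2Cl. In this numbering the target is 4R,5S,6S,7S,8S,9S,10S,11S.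

**Step 1**
Reactants: 1 (S)-4-benzyloxazolidin-2-one; 2 methyl 4-chloro-4-oxobutanoate
Product: 3 (S)-4-benzyl-3-(4-methoxy-4-oxobutanoyl)oxazolidin-2-one
Conditions: n-BuLi, THF, −78 °C; then 2, −78 → 0 °C
Reagents that add atoms: none
Why: N-acylation of the lithium oxazolidinide by the acid chloride is much faster than attack at the methyl ester, so the succinate half-ester imide should form cleanly; no stereocentre is created.

**Step 2**
Reactants: 3 imide; 4 acrolein
Product: 6 (S)-4-benzyl-3-[(2R,3S)-5-oxo-2-vinyltetrahydrofuran-3-carbonyl]oxazolidin-2-one (trans lactone; ring C2 = C6 and ring C3 = C7 of the target), via open-chain syn-aldol adduct 5 (not isolated)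
Conditions: n-Bu2BOSO2CF3, i-Pr2NEt, CH2Cl2, −78 → 0 °C; 4, −78 → 0 °C; pH 7 buffer, MeOH, H2O2, 0 °C; then pyridinium p-toluenesulfonate (cat.), toluene, 60 °C
Reagents that add atoms: none
Why: Evans syn-aldol reaction: the Z boron enolate formed at C7 (α to the imide, not to the ester) adds to acrolein through a Zimmerman–Traxler chair on the enolate face away from the benzyl group, setting C7 and C6, and the γ-hydroxy ester then lactonises under mild acid to the trans-disubstituted butanolide.

**Step 3**
Reactants: 6 vinyl lactone imide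
Product: 7 (S)-4-benzyl-3-[(2S,3S)-2-formyl-5-oxotetrahydrofuran-3-carbonyl]oxazolidin-2-one (C5 aldehyde)
Conditions: O3, CH2Cl2/MeOH, −78 °C; PPh3, −78 → 23 °C
Reagents that add atoms: ozone, [O-][O+]=O
Why: Ozonolysis with reductive work-up cleaves the only C=C bond to the C5 aldehyde without touching C6 or C7.

**Step 4**
Reactants: 7 aldehyde
Product: 8 (S)-4-benzyl-3-{(2S,3S)-2-[(1S,2S)-1-hydroxy-2-methylbut-3-en-1-yl]-5-oxotetrahydrofuran-3-carbonyl}oxazolidin-2-one (C5 alcohol, C4 methyl, C2=C3 vinyl)
Conditions: pre-formed (E)-crotyl-B(Ipc)2 (from trans-2-butene, KOt-Bu, n-BuLi, (−)-Ipc2BOMe, BF3·OEt2), THF/Et2O, −78 °C; then ethanolamine, 0 → 23 °C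
Reagents that add atoms: (E)-crotylbis(isopinocampheyl)borane from (+)-α-pinene, C/C=C/CB([C@@H]1C[C@@H]2C[C@H]([C@H]1C)C2(C)C)[C@@H]1C[C@@H]2C[C@H]([C@H]1C)C2(C)C
Why: Brown crotylboration: the E-crotylborane reacts through a chair transition state to give the 4,5-anti pair, and the isopinocampheyl groups derived from (+)-α-pinene direct attack to the Si face of the aldehyde, overriding its weaker Felkin bias and placing the C5 hydroxyl syn to the C6 oxygen as in the target.

**Step 5**
Reactants: 8 C5 alcohol
Product: 9 C5 tert-butyldimethylsilyl ether of 8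
Conditions: t-BuMe2SiOSO2CF3, 2,6-lutidine, CH2Cl2, −78 → 0 °C
Reagents that add atoms: tert-butyldimethylsilyl triflate, CC(C)(C)[Si](C)(C)OS(=O)(=O)C(F)(F)F
Why: Silylation with the silyl triflate protects the hindered C5 alcohol so that it neither lactonises nor eliminates later.

**Step 6**
Reactants: 9 silyl ether imide
Product: 10 S-ethyl thioester at C8 (lactone with the C5-silyloxy C4-methyl butenyl chain on C6; auxiliary removed)
Conditions: EtSH, n-BuLi, THF, 0 °C; then NH4Cl (aq)
Reagents that add atoms: ethanethiol, CCS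
Why: Thiolate cleavage of the N-acyl oxazolidinone at the exocyclic carbonyl gives the thioester and returns the auxiliary, the weakly basic thiolate leaving the C7 stereocentre and the β-acyloxy (lactone) bond intact.

**Step 7**
Reactants: 10 thioester; 11 (2-methylprop-1-en-1-yl)boronic acid
Product: 12 C8 enone (3-methylbut-2-enoyl group on C7 of the lactone)
Conditions: Pd2(dba)3 (tris(dibenzylideneacetone)dipalladium, cat.), P(2-furyl)3, cuprous thiophene-2-carboxylate CuO2CC4H3S (1.5 equiv), THF, 50 °C
Reagents that add atoms: none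
Why: Liebeskind–Srogl cross-coupling of a thioester with an alkenylboronic acid forms the C8–C9 bond under neutral, base-free conditions that should not epimerise or eliminate at C7.

**Step 8**
Reactants: 12 enone
Product: 13 C8 allylic alcohol ((R)-1-hydroxy-3-methylbut-2-enyl group on C7; target configuration at C8)
Conditions: (R)-1-methyl-3,3-diphenyltetrahydro-1H,3H-pyrrolo[1,2-c][1,3,2]oxazaborole ((R)-Me-CBS, 20 mol%), catecholborane, toluene, −78 °C
Reagents that add atoms: none
Why: Corey–Bakshi–Shibata reduction: hydride is delivered to the ketone face defined by the catalyst with the alkenyl group as the large substituent, which is also the Felkin–Anh face (attack anti to C6), setting the C8 carbinol of the target, and catecholborane at −78 °C leaves the lactone and the vinyl group untouched.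

**Step 9**
Reactants: 13 C8 alcohol
Product: 14 C8 triethylsilyl ether of 13
Conditions: Et3SiCl, imidazole, CH2Cl2, 0 → 23 °C
Reagents that add atoms: chlorotriethylsilane, CC[Si](Cl)(CC)CC
Why: Temporary silyl protection of the C8 hydroxyl allows the lactone to be enolised in the next step.

**Step 10**
Reactants: 14 lactone
Product: 17 α-methylene lactone (C11=C13), via Mannich base 15 (not isolated), via trimethylammonium iodide 16 (not isolated)
Conditions: LiN(i-Pr)2, THF, −78 °C; CH2=NMe2 I (Eschenmoser's salt), −78 → 23 °C; MeI, MeOH/THF, 23 °C; DBU, CH2Cl2, 23 °C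
Reagents that add atoms: N,N-dimethylmethyleneiminium iodide, C=[N+](C)C.[I-]
Why: Lactone enolate aminomethylation with Eschenmoser's salt followed by N-methylation and E1cB elimination (α-methylenation of a lactone) installs C13; C11 becomes sp2, so no stereocentre is kept.

**Step 11**
Reactants: 17 α-methylene lactone
Product: 18 11,13-spiro-epoxy lactone (epoxide oxygen on C11 trans to C8)
Conditions: t-BuOOH, DBU, CH2Cl2, 0 → 23 °C
Reagents that add atoms: tert-butyl hydroperoxide, CC(C)(C)OO
Why: Weitz–Scheffer-type nucleophilic epoxidation: tert-butylperoxide adds to C13 of the electron-poor methylene lactone (the two electron-rich alkenes do not react) and the resulting lactone enolate should close the oxirane from the face anti to the bulky C7 substituent, placing the C11 oxygen trans to C8.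

**Step 12**
Reactants: 18 spiro-epoxide
Product: 20 C8,C11-diol chlorohydrin (C13–Cl, C11–OH, C8–OH, C5–OTBS), via chlorohydrin triethylsilyl ether 19 (not isolated)
Conditions: LiCl, AcOH, THF, 23 °C; then H2O (AcOH/THF/H2O 3:1:1), 23 °C
Reagents that add atoms: lithium chloride, [Li+].[Cl-]
Why: Lithium-assisted opening of the spiro-epoxide by chloride occurs by SN2 at the primary C13 (the tertiary α-acyl C11 cannot ionise), keeping the C11 configuration, and aqueous acetic acid then cleaves the secondary triethylsilyl ether but not the tert-butyldimethylsilyl ether.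

**Step 13**
Reactants: 20 diol; 21 tigloyl chloride ((E)-2-methylbut-2-enoyl chloride)
Product: 22 C8 tiglate (C11–OH free)
Conditions: pyridine, 4-(dimethylamino)pyridine (cat.), CH2Cl2, 0 → 23 °C
Reagents that add atoms: none
Why: Acylation with the acid chloride and a nucleophilic pyridine catalyst esterifies the secondary C8 alcohol, while the tertiary α-hydroxy lactone oxygen at C11 is too hindered to react.

**Step 14**
Reactants: 22 tiglate
Product: 23 C11 triethylsilyl ether of 22
Conditions: Et3SiOSO2CF3, 2,6-lutidine, CH2Cl2, −78 → 0 °C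
Reagents that add atoms: triethylsilyl triflate, CC[Si](CC)(CC)OS(=O)(=O)C(F)(F)F
Why: The silyl triflate silylates the tertiary C11 alcohol, removing the only free hydroxyl before the enolisation chemistry.

**Step 15**
Reactants: 23 terminal alkene
Product: 24 C3 methyl ketone
Conditions: PdCl2 (10 mol%), CuCl, O2 (1 atm), DMF/H2O 7:1, 23 °C
Reagents that add atoms: water, O
Why: Tsuji–Wacker oxidation converts the monosubstituted alkene to the methyl ketone with Markovnikov selectivity and leaves the trisubstituted isobutenyl and tiglate alkenes untouched.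

**Step 16**
Reactants: 24 isobutenyl compound
Product: 25 (E)-allylic alcohol (C1–OH; C8 cis to the C10 methyl)
Conditions: SeO2 (cat.), t-BuOOH, CH2Cl2, 23 °C
Reagents that add atoms: selenium dioxide (oxygen donor, turned over by the hydroperoxide), O=[Se]=O; tert-butyl hydroperoxide, CC(C)(C)OO
Why: Catalytic SeO2 allylic oxidation (ene reaction then 2,3-sigmatropic shift) hydroxylates the E methyl group of the electron-rich isobutenyl unit, giving the E allylic alcohol; the conjugated tiglate alkene is much less reactive.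

**Step 17**
Reactants: 25 allylic alcohol
Product: 26 9,10-epoxy alcohol ((2S,3S) in glycidol numbering: C10 S, C9 S)
Conditions: Ti(OiPr)4 (20 mol%), diethyl L-(+)-tartrate (24 mol%), t-BuOOH, 4 Å molecular sieves, CH2Cl2, −20 °C
Reagents that add atoms: tert-butyl hydroperoxide, CC(C)(C)OO
Why: Sharpless asymmetric epoxidation of the primary E allylic alcohol with the L-(+)-tartrate ligand delivers oxygen to the face that gives the (2S,3S) glycidol-type epoxide, fixing C9 in the target configuration and C10 in the opposite one, to be inverted later.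

**Step 18**
Reactants: 26 epoxy alcohol
Product: 27 glycidic acid (C1 carboxylic acid)
Conditions: 2,2,6,6-tetramethylpiperidine-1-oxyl (20 mol%), PhI(OAc)2, MeCN/H2O 1:1, 23 °C
Reagents that add atoms: water, O
Why: Nitroxyl-catalysed oxidation with PhI(OAc)2 in wet acetonitrile takes the primary alcohol through the aldehyde hydrate to the glycidic acid without opening the epoxide.

**Step 19**
Reactants: 27 glycidic acid
Product: 28 pentafluorophenyl glycidate
Conditions: C6F5OH, N-(3-dimethylaminopropyl)-N′-ethylcarbodiimide hydrochloride, CH2Cl2, 0 → 23 °C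
Reagents that add atoms: pentafluorophenol, Oc1c(F)c(F)c(F)c(F)c1F
Why: Carbodiimide coupling gives the pentafluorophenyl ester, an acyl donor reactive enough for C-acylation yet stable enough to be purified.

**Step 20**
Reactants: 28 pentafluorophenyl glycidate
Product: 30 furanone-bridged ten-membered lactone (C9–OH free, C5–OTBS, C11–OTES), via macrocyclic epoxy diketone 29 (not isolated)
Conditions: Mg(OSO2CF3)2, i-Pr2NEt, CH2Cl2/MeCN 5:1, slow addition of 28 to 0.001 M, 23 → 40 °C
Reagents that add atoms: none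
Why: Proposed new method: Magnesium bound to the ketone lets the amine deprotonate C2 reversibly (soft enolisation); the magnesium enolate attacks the glycidate carbonyl C1, pentafluorophenoxide leaves, and the new 1,3-diketone is trapped at once as its magnesium enolate, whose C3 oxygen then attacks C10 from the rear while magnesium bridges the C1 carbonyl and the epoxide oxygen, so the oxirane opens to the C9 alkoxide. The closest known reaction types are the soft-enolisation C-acylation of ketones by activated esters to 1,3-diketones (intermolecular), the Masamune–Roush soft-enolisation macrocyclisation, the closure of 1,3-diketones carrying an α′ leaving group to 3(2H)-furanones, and the chelation-controlled opening of glycidic esters at C-α; their combination in a ring-forming cascade has not been shown. The ten-membered carbocycle closes by a 10-(enolendo)-exo-trig acyl substitution and the furanone by a 5-exo-tet O-alkylation that uses the in-plane lone pair of the enolate oxygen. C10 is the only stereocentre formed: it is set by SN2 inversion of the C10 centre of the Sharpless epoxide, which places the furanone oxygen anti to the C9 hydroxyl, whose configuration is carried over unchanged. The step needs C- over O-acylation and methyl over C4 enolisation, secured by the chelated magnesium enolate and by the fact that only acylation at C2 gives a diketone that is removed as a stable enolate; it needs ring closure over oligomerisation, secured by high dilution and slow addition; and it needs 5-exo attack at C10 over 6-endo attack at C9, secured by the shorter tether and by chelate activation of the C10–O bond, the non-nucleophilic triflate counter-ion preventing halide opening. The lactone and the glycidate have no α-hydrogen, the C11 hydroxyl is silylated, and the tiglate is a poor acyl donor, so acyl shift to the C9 oxygen is not expected.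

**Step 21**
Reactants: 30 bis-silyl ether
Product: 31 target, CNP0340393.1
Conditions: HF·pyridine, pyridine, THF, 0 → 23 °C
Reagents that add atoms: none
Why: Fluoride cleaves both silyl ethers under acidic conditions that preserve the base-sensitive chlorohydrin, the tiglate and the furanone.

**Compound list**

1 | (S)-4-benzyloxazolidin-2-one | O=C1N[C@@H](Cc2ccccc2)CO1 | starting material
2 | methyl 4-chloro-4-oxobutanoate | COC(=O)CCC(Cl)=O | starting material
3 | (S)-4-benzyl-3-(4-methoxy-4-oxobutanoyl)oxazolidin-2-one | COC(=O)CCC(=O)N1[C@@H](Cc2ccccc2)COC1=O | intermediate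
4 | acrolein | C=CC=O | starting material
5 | methyl (3S,4R)-3-[(S)-4-benzyl-2-oxooxazolidine-3-carbonyl]-4-hydroxyhex-5-enoate (syn-aldol adduct) | O=C(N1[C@@H](Cc2ccccc2)COC1=O)[C@@H](CC(=O)OC)[C@H](O)C=C | intermediate (not isolated)
6 | (S)-4-benzyl-3-[(2R,3S)-5-oxo-2-vinyltetrahydrofuran-3-carbonyl]oxazolidin-2-one | O=C(N1[C@@H](Cc2ccccc2)COC1=O)[C@@H]3[C@H](OC(=O)C3)C=C | intermediate
7 | (S)-4-benzyl-3-[(2S,3S)-2-formyl-5-oxotetrahydrofuran-3-carbonyl]oxazolidin-2-one | O=C(N1[C@@H](Cc2ccccc2)COC1=O)[C@@H]3[C@H](OC(=O)C3)C=O | intermediate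
8 | (S)-4-benzyl-3-{(2S,3S)-2-[(1S,2S)-1-hydroxy-2-methylbut-3-en-1-yl]-5-oxotetrahydrofuran-3-carbonyl}oxazolidin-2-one | O=C(N1[C@@H](Cc2ccccc2)COC1=O)[C@@H]3[C@H](OC(=O)C3)[C@@H](O)[C@@H](C)C=C | intermediate
9 | C5 tert-butyldimethylsilyl ether of 8 | O=C(N1[C@@H](Cc2ccccc2)COC1=O)[C@@H]3[C@H](OC(=O)C3)[C@@H](O[Si](C)(C)C(C)(C)C)[C@@H](C)C=C | intermediate
10 | S-ethyl thioester at C8: trans lactone with C(=O)SEt on C7 and the (1S,2S)-1-(TBSO)-2-methylbut-3-enyl chain on C6 | CCSC(=O)[C@@H]1[C@H](OC(=O)C1)[C@@H](O[Si](C)(C)C(C)(C)C)[C@@H](C)C=C | intermediate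
11 | (2-methylprop-1-en-1-yl)boronic acid | CC(C)=CB(O)O | starting material
12 | C8 enone: as 10 with a 3-methylbut-2-enoyl group on C7 | CC(C)=CC(=O)[C@@H]1[C@H](OC(=O)C1)[C@@H](O[Si](C)(C)C(C)(C)C)[C@@H](C)C=C | intermediate
13 | C8 alcohol: as 12 with an (R)-1-hydroxy-3-methylbut-2-enyl group on C7 | O[C@H](C=C(C)C)[C@@H]1[C@H](OC(=O)C1)[C@@H](O[Si](C)(C)C(C)(C)C)[C@@H](C)C=C | intermediate
14 | C8 triethylsilyl ether of 13 | CC[Si](CC)(CC)O[C@H](C=C(C)C)[C@@H]1[C@H](OC(=O)C1)[C@@H](O[Si](C)(C)C(C)(C)C)[C@@H](C)C=C | intermediate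
15 | Mannich base: 14 with CH2NMe2 on C11, trans to C8 | CC[Si](CC)(CC)O[C@H](C=C(C)C)[C@@H]1[C@H](OC(=O)[C@H]1CN(C)C)[C@@H](O[Si](C)(C)C(C)(C)C)[C@@H](C)C=C | intermediate (not isolated)
16 | trimethylammonium iodide of 15 | CC[Si](CC)(CC)O[C@H](C=C(C)C)[C@@H]1[C@H](OC(=O)[C@H]1C[N+](C)(C)C)[C@@H](O[Si](C)(C)C(C)(C)C)[C@@H](C)C=C.[I-] | intermediate (not isolated)
17 | α-methylene lactone (C11=C13) | CC[Si](CC)(CC)O[C@H](C=C(C)C)[C@@H]1[C@H](OC(=O)C1=C)[C@@H](O[Si](C)(C)C(C)(C)C)[C@@H](C)C=C | intermediate
18 | 11,13-spiro-epoxy lactone, epoxide oxygen trans to C8 | CC[Si](CC)(CC)O[C@H](C=C(C)C)[C@@H]1[C@H](OC(=O)[C@]1(O2)C2)[C@@H](O[Si](C)(C)C(C)(C)C)[C@@H](C)C=C | intermediate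
19 | chlorohydrin (C11–OH, C13–Cl) with C8–OTES | CC[Si](CC)(CC)O[C@H](C=C(C)C)[C@@H]1[C@H](OC(=O)[C@]1(O)CCl)[C@@H](O[Si](C)(C)C(C)(C)C)[C@@H](C)C=C | intermediate (not isolated)
20 | chlorohydrin diol (C8–OH, C11–OH, C13–Cl, C5–OTBS) | O[C@H](C=C(C)C)[C@@H]1[C@H](OC(=O)[C@]1(O)CCl)[C@@H](O[Si](C)(C)C(C)(C)C)[C@@H](C)C=C | intermediate
21 | tigloyl chloride, (E)-2-methylbut-2-enoyl chloride | C/C=C(\C)C(Cl)=O | starting material
22 | C8 tiglate of 20 | C/C=C(\C)C(=O)O[C@H](C=C(C)C)[C@@H]1[C@H](OC(=O)[C@]1(O)CCl)[C@@H](O[Si](C)(C)C(C)(C)C)[C@@H](C)C=C | intermediate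
23 | C11 triethylsilyl ether of 22 | C/C=C(\C)C(=O)O[C@H](C=C(C)C)[C@@H]1[C@H](OC(=O)[C@]1(O[Si](CC)(CC)CC)CCl)[C@@H](O[Si](C)(C)C(C)(C)C)[C@@H](C)C=C | intermediate
24 | C3 methyl ketone | C/C=C(\C)C(=O)O[C@H](C=C(C)C)[C@@H]1[C@H](OC(=O)[C@]1(O[Si](CC)(CC)CC)CCl)[C@@H](O[Si](C)(C)C(C)(C)C)[C@@H](C)C(C)=O | intermediate
25 | (E)-allylic alcohol (C1–OH) | C/C=C(\C)C(=O)O[C@H](/C=C(\C)CO)[C@@H]1[C@H](OC(=O)[C@]1(O[Si](CC)(CC)CC)CCl)[C@@H](O[Si](C)(C)C(C)(C)C)[C@@H](C)C(C)=O | intermediate
26 | 9,10-epoxy alcohol (9S,10S) | C/C=C(\C)C(=O)O[C@H]([C@@H]2O[C@@]2(C)CO)[C@@H]1[C@H](OC(=O)[C@]1(O[Si](CC)(CC)CC)CCl)[C@@H](O[Si](C)(C)C(C)(C)C)[C@@H](C)C(C)=O | intermediate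
27 | glycidic acid (C1 acid) | C/C=C(\C)C(=O)O[C@H]([C@@H]2O[C@@]2(C)C(O)=O)[C@@H]1[C@H](OC(=O)[C@]1(O[Si](CC)(CC)CC)CCl)[C@@H](O[Si](C)(C)C(C)(C)C)[C@@H](C)C(C)=O | intermediate
28 | pentafluorophenyl glycidate | C/C=C(\C)C(=O)O[C@H]([C@@H]2O[C@@]2(C)C(=O)Oc3c(F)c(F)c(F)c(F)c3F)[C@@H]1[C@H](OC(=O)[C@]1(O[Si](CC)(CC)CC)CCl)[C@@H](O[Si](C)(C)C(C)(C)C)[C@@H](C)C(C)=O | intermediate
29 | macrocyclic 9,10-epoxy 1,3-diketone (ten-membered ring closed at C1–C2) | C/C=C(\C)C(=O)O[C@H]1[C@@H]2[C@H](OC(=O)[C@]2(O[Si](CC)(CC)CC)CCl)[C@@H](O[Si](C)(C)C(C)(C)C)[C@@H](C)C(=O)CC(=O)[C@]3(C)O[C@@H]13 | intermediate (not isolated)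
30 | 5-O-TBS, 11-O-TES ether of the target | C/C=C(\C)C(=O)O[C@H]1[C@@H]2[C@H](OC(=O)[C@]2(O[Si](CC)(CC)CC)CCl)[C@@H](O[Si](C)(C)C(C)(C)C)[C@@H](C)C2=CC(=O)[C@@](C)(O2)[C@H]1O | intermediate
31 | CNP0340393.1 | C/C=C(\C)C(=O)O[C@H]1[C@@H]2[C@H](OC(=O)[C@]2(O)CCl)[C@@H](O)[C@@H](C)C2=CC(=O)[C@@](C)(O2)[C@H]1O | target

**Step count and risks**

Total step count: 21. Longest linear sequence: 21 steps (from 1).

Steps most likely to fail:

1. Step 20 (Proposed new method). Intermolecular acylation may outrun closure of the ten-membered ring and give oligomers. Enolisation toward C4 may epimerise C4 or eliminate the C5 silyloxy group. The epoxide may open at C9, or at C10 without clean inversion. Fallback with known reaction types, setting out from 26: Dess–Martin oxidation gives the epoxy aldehyde F1. Intramolecular aldol addition of the kinetic lithium enolate of the methyl ketone (LiN(SiMe3)2, THF, −78 °C, high dilution) gives the macrocyclic β-hydroxy ketone F2 as a C1 epimer mixture. A second Dess–Martin oxidation gives the 1,3-diketone 29, isolated this time, and DBU in MeCN at 23 °C closes the furanone by 5-exo O-alkylation of the diketone at the epoxide. The fallback comes back at 30.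

2. Step 11. Facial discrimination in the oxirane-closing step may be poor, because the C6 side chain shields the face opposite to the C7 substituent, and the C11 epimer would then form. Fallback, setting out from 14: enolate alkylation (LiN(i-Pr)2, THF, −78 °C; 4-methoxybenzyl chloromethyl ether) anti to the C7 substituent gives the 4-methoxybenzyloxymethyl lactone F3. Enolate hydroxylation (KN(SiMe3)2, 3-phenyl-2-(phenylsulfonyl)oxaziridine, −78 °C), again anti to the C7 substituent, gives the tertiary alcohol F4 with the target configuration at C11. DDQ in wet CH2Cl2 gives the diol F5, selective primary sulfonylation (TsCl, pyridine) gives the tosylate F6, and K2CO3 in MeOH closes the epoxide. The fallback comes back at 18.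

3. Step 16. Over-oxidation to the enal, competing oxidation of the tiglate methyl groups or of the position α to the methyl ketone, and stalled conversion are all possible. Fallback, setting out from 24: ozonolysis with controlled ozone uptake (O3, CH2Cl2, −78 °C; PPh3), the conjugated tiglate alkene reacting more slowly, gives the C9 aldehyde F7. Wittig olefination with 2-(triphenylphosphoranylidene)propanal gives the (E)-enal F8, and NaBH(OAc)3 reduces the aldehyde in the presence of the methyl ketone. The fallback comes back at 25.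

**Further compounds**

F1 | step 20 | 9,10-epoxy aldehyde (C1 aldehyde of 26) | C/C=C(\C)C(=O)O[C@H]([C@@H]2O[C@@]2(C)C=O)[C@@H]1[C@H](OC(=O)[C@]1(O[Si](CC)(CC)CC)CCl)[C@@H](O[Si](C)(C)C(C)(C)C)[C@@H](C)C(C)=O
F2 | step 20 | macrocyclic β-hydroxy ketone (C1 carbinol, C1 epimers) | C/C=C(\C)C(=O)O[C@H]1[C@@H]2[C@H](OC(=O)[C@]2(O[Si](CC)(CC)CC)CCl)[C@@H](O[Si](C)(C)C(C)(C)C)[C@@H](C)C(=O)CC(O)[C@]3(C)O[C@@H]13
F3 | step 11 | lactone 14 carrying a (4-methoxybenzyloxy)methyl group on C11, trans to C8 | CC[Si](CC)(CC)O[C@H](C=C(C)C)[C@@H]1[C@H](OC(=O)[C@H]1COCc2ccc(OC)cc2)[C@@H](O[Si](C)(C)C(C)(C)C)[C@@H](C)C=C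
F4 | step 11 | C11 tertiary alcohol with C13–O–(4-methoxybenzyl) | CC[Si](CC)(CC)O[C@H](C=C(C)C)[C@@H]1[C@H](OC(=O)[C@]1(O)COCc2ccc(OC)cc2)[C@@H](O[Si](C)(C)C(C)(C)C)[C@@H](C)C=C
F5 | step 11 | 11,13-diol | CC[Si](CC)(CC)O[C@H](C=C(C)C)[C@@H]1[C@H](OC(=O)[C@]1(O)CO)[C@@H](O[Si](C)(C)C(C)(C)C)[C@@H](C)C=C
F6 | step 11 | 13-O-tosylate of the 11,13-diol | CC[Si](CC)(CC)O[C@H](C=C(C)C)[C@@H]1[C@H](OC(=O)[C@]1(O)COS(=O)(=O)c2ccc(C)cc2)[C@@H](O[Si](C)(C)C(C)(C)C)[C@@H](C)C=C
F7 | step 16 | C9 aldehyde | C/C=C(\C)C(=O)O[C@H](C=O)[C@@H]1[C@H](OC(=O)[C@]1(O[Si](CC)(CC)CC)CCl)[C@@H](O[Si](C)(C)C(C)(C)C)[C@@H](C)C(C)=O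
F8 | step 16 | (E)-enal (C1 aldehyde) | C/C=C(\C)C(=O)O[C@H](/C=C(\C)C=O)[C@@H]1[C@H](OC(=O)[C@]1(O[Si](CC)(CC)CC)CCl)[C@@H](O[Si](C)(C)C(C)(C)C)[C@@H](C)C(C)=O
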